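The hydroquinone ring is made last, from an acyclic terminal alkyne, by a Dötz benzannulation. The step exploits the 2-alkyl-1,4-dioxygenated benzene ring. Ar-C1 (bearing benzylic C19) and Ar-C6 are the two alkyne carbons, Ar-C2 (O) comes from CO, and Ar-C3, Ar-C4 and Ar-C5 (O) come from a vinyl(methoxy)carbene. One operation therefore forms Ar-C1–Ar-C2, Ar-C2–Ar-C3 and Ar-C5–Ar-C6 and sets the para oxygens. The precursor is the skipped enyne 20, which already holds the sclareolide-derived drim-7-ene decalin, the E C17=C18 alkene and the Z enol carbamate at C13, joined by syn-carbocupration of an ynol carbamate.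

Key step: step 14

Remark (numbering): drimane numbering for the decalin (ring A = C1–C5, C10; ring B = C5–C10); side chain C11–C19 from C9; enol carbon C20; arene Ar-C1 to Ar-C6 (Ar-C1 bears C19, oxygens on Ar-C2 and Ar-C5).

Remark (assumption): the target is drawn as the free hydrogen sulfate. The route makes its sodium salt, the form to be stored, and liberates the drawn acid by a cold proton exchange in the last work-up.

Remark (carbene partner): the parent vinyl(methoxy)carbene complex polymerises readily, so its 2-(trimethylsilyl)vinyl analogue 25 is used. Silicon leaves the ring carbon during aromatisation, so the same three bonds and the same arene result.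

Step 1
Reactants: 1 (+)-sclareolide
Product: 2 11-homodrimane-8α,12-diol
Conditions: LiAlH4, THF, 0 °C → rt
Reagents that add atoms: none
Why: Hydride reduction of the lactone to the diol, which touches none of the stereocentres C5, C8, C9 and C10.

Step 2
Reactants: 2 11-homodrimane-8α,12-diol
Product: 3 12-acetoxy-11-homodriman-8α-ol
Conditions: Ac2O, pyridine, CH2Cl2, 0 °C → rt
Reagents that add atoms: acetic anhydride CC(=O)OC(C)=O
Why: Chemoselective acylation of the primary alcohol beside the hindered tertiary one; the acetate keeps O-12 from closing a tetrahydrofuran onto C8 in step 3.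

Step 3
Reactants: 3 12-acetoxy-11-homodriman-8α-ol
Product: 4 11-homodrim-7-en-12-yl acetate
Conditions: p-TsOH·H2O (5 mol%), toluene, 60 °C, stopped at full conversion; chromatography on AgNO3-impregnated silica
Reagents that add atoms: none
Why: E1 dehydration in which the tertiary C8 cation should lose the axial 7α-hydrogen faster than the hindered 9α-methine hydrogen or a methyl hydrogen (the proton loss that ends acid-mediated polyene cyclisations in drim-7-enes), with minor Δ8(17) and Δ8(9) isomers removed by argentation chromatography and C9 left untouched.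

Step 4
Reactants: 4 11-homodrim-7-en-12-yl acetate
Product: 5 11-homodrim-7-en-12-ol
Conditions: K2CO3, MeOH, rt
Reagents that add atoms: none
Why: Base-catalysed transesterification of a primary acetate, without effect on the Δ7 alkene.

Step 5
Reactants: 5 11-homodrim-7-en-12-ol
Product: 6 12-iodo-11-homodrim-7-ene
Conditions: I2, PPh3, imidazole, CH2Cl2, 0 °C → rt
Reagents that add atoms: iodine II
Why: Appel-type iodination of an unhindered primary alcohol by SN2 displacement of the oxyphosphonium group.

Step 6
Reactants: 6 12-iodo-11-homodrim-7-ene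
Product: 7 terminal alkyne C9–C11H2–C12H2–C13≡C20H
Conditions: LiC≡CH·H2NCH2CH2NH2, DMSO, rt
Reagents that add atoms: lithium acetylide (ethylenediamine complex) [Li]C#C
Why: SN2 alkylation of lithium acetylide by the primary iodide in DMSO, which adds C13 and C20.

Step 7
Reactants: 7 terminal alkyne C9–C11H2–C12H2–C13≡C20H
Product: 10 ynol carbamate C13≡C20–OC(O)N(i-Pr)2, via lithium acetylide 8 (not isolated), via lithium ynolate 9 (not isolated)
Conditions: n-BuLi, THF, −78 °C; t-BuOOLi (from t-BuOOH and LiN(SiMe3)2), −78 → 0 °C; ClC(O)N(i-Pr)2, 0 °C → rt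
Reagents that add atoms: tert-butyl hydroperoxide CC(C)(C)OO; N,N-diisopropylcarbamoyl chloride CC(C)N(C(C)C)C(=O)Cl
Why: Oxidation of a lithium acetylide with lithium tert-butyl peroxide gives the lithium ynolate, which the hindered carbamoyl chloride acylates on oxygen (the known route to O-alkynyl carbamates).

Step 8
Reactants: 11 pent-4-yn-1-ol
Product: 13 (E)-3-methylhex-2-ene-1,6-diol, via alkenylalane 12 (not isolated)
Conditions: Me3Al (3 equiv), Cp2ZrCl2 (0.25 equiv), CH2Cl2, 0 °C → rt; then n-BuLi, (CH2O)n, THF, −78 °C → rt; aq. HCl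
Reagents that add atoms: trimethylaluminium C[Al](C)C; paraformaldehyde (as formaldehyde) C=O
Why: Negishi carboalumination adds CH3 and Al syn across the alkyne (CH3 to C17, Al to C18), and hydroxymethylation of the alkenylalanate with retention fixes the E C17=C18 geometry and adds C19.

Step 9
Reactants: 13 (E)-3-methylhex-2-ene-1,6-diol
Product: 14 (E)-1,6-dibromo-3-methylhex-2-ene
Conditions: CBr4, PPh3, CH2Cl2, 0 °C
Reagents that add atoms: carbon tetrabromide BrC(Br)(Br)Br
Why: Appel bromination of both primary alcohols by SN2, without allylic transposition or loss of alkene geometry.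

Step 10
Reactants: 14 (E)-1,6-dibromo-3-methylhex-2-ene
Product: 15 (E)-(8-bromo-5-methyloct-4-en-1-yn-1-yl)trimethylsilane
Conditions: Me3SiC≡CH, EtMgBr, THF, 0 °C; then 14, CuBr·SMe2 (10 mol%), THF, 0 °C → rt
Reagents that add atoms: ethynyltrimethylsilane C#C[Si](C)(C)C
Why: Copper-catalysed coupling of an alkynyl Grignard reagent with the allylic bromide at its CH2 end (the γ-carbon is fully substituted), which the saturated primary bromide survives.

Step 11
Reactants: 10 ynol carbamate C13≡C20–OC(O)N(i-Pr)2; 15 (E)-(8-bromo-5-methyloct-4-en-1-yn-1-yl)trimethylsilane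
Product: 19 (Z)-enol carbamate carrying the C-silylated skipped enyne, via Grignard reagent 16 (not isolated), via alkylcopper 17 (not isolated), via alkenylcopper adduct 18 (not isolated)
Conditions: 15 (1.6 equiv), Mg, Et2O, reflux; CuBr·SMe2 (1.6 equiv), Et2O, −40 °C; 10, −40 → −10 °C; aq. NH4Cl
Reagents that add atoms: none
Why: Syn-carbocupration of an O-alkynyl carbamate in which the carbamate carbonyl holds copper on C20, so the alkyl group adds to C13 cis to copper and protonation with retention leaves O cis to C12, the Z enol geometry of the target.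

Step 12
Reactants: 19 (Z)-enol carbamate carrying the C-silylated skipped enyne
Product: 20 (Z)-enol carbamate carrying the terminal skipped enyne
Conditions: K2CO3, MeOH/THF, 0 °C → rt
Reagents that add atoms: none
Why: Methanolysis of the alkynyl C–Si bond under mild base, which should leave the hindered enol carbamate and the skipped enyne unisomerised.

Step 13
Reactants: 21 (E)-(2-bromovinyl)trimethylsilane; 22 chromium hexacarbonyl Cr(CO)6
Product: 25 pentacarbonyl{methoxy[(E)-2-(trimethylsilyl)vinyl]carbene}chromium, via vinyllithium 23 (not isolated), via lithium acylchromate 24 (not isolated)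
Conditions: t-BuLi (2 equiv), Et2O, −78 °C; Cr(CO)6, Et2O, −78 °C → rt; Me3OBF4, CH2Cl2, 0 °C
Reagents that add atoms: trimethyloxonium tetrafluoroborate C[O+](C)C.F[B-](F)(F)F
Why: Fischer carbene synthesis, in which the vinyllithium adds to a carbonyl ligand of Cr(CO)6 and the acylchromate is methylated on oxygen.

Step 14
Reactants: 20 (Z)-enol carbamate carrying the terminal skipped enyne; 25 pentacarbonyl{methoxy[(E)-2-(trimethylsilyl)vinyl]carbene}chromium
Product: 27 4-methoxyphenol of the full skeleton, via aryl trimethylsilyl ether 26 (not isolated)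
Conditions: 25 (1.5 equiv), THF, 50 °C, argon; then air, MeCN, rt; 10% aq. citric acid
Reagents that add atoms: none
Why: Loss of one CO from 25 opens a site on chromium, the terminal alkyne of 20 inserts into the Cr=C bond (Ar-C6–Ar-C5), a carbonyl ligand inserts to give the chromium-bound dienylketene (Ar-C1–Ar-C2), and the cyclohexadienone formed on ring closure aromatises by a 1,3-shift of silicon from Ar-C3 to oxygen; air then removes the Cr(CO)3 fragment and the work-up hydrolyses the aryl silyl ether 26. The closest known reaction type is the Dötz benzannulation of alkenyl(alkoxy)carbene chromium complexes with terminal alkynes, including 2-silylvinyl complexes as stable stand-ins for the parent vinyl complex. The one ring closes by thermal 6π-electrocyclisation of the hexatriene unit of the dienylketene (Ar-C2–Ar-C3), and no stereocentre is formed. The step needs regiocontrol in the alkyne insertion: the substituted alkyne carbon (bearing C19H2) stays away from the carbene carbon and ends next to the CO-derived carbon, while the terminal CH ends next to C–OMe, which fixes the 2-alkyl-4-methoxyphenol pattern. It also needs chemoselectivity, which the neutral conditions should give: the enol carbamate and the Δ7 and C17=C18 alkenes do not react, and the one-carbon tether at C19 is too short for cyclopropanation by the vinylcarbene intermediate.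

Step 15
Reactants: 27 4-methoxyphenol of the full skeleton
Product: 28 2-alkyl-1,4-benzoquinone
Conditions: (NH4)2Ce(NO3)6 (2.2 equiv), MeCN/H2O, 0 °C
Reagents that add atoms: water O
Why: Oxidative demethylation of a 4-methoxyphenol to the para-quinone, fast at 0 °C and established beside trisubstituted alkenes in prenylated quinone chemistry.

Step 16
Reactants: 28 2-alkyl-1,4-benzoquinone
Product: 29 hydroquinone
Conditions: Na2S2O4, THF/H2O, rt, argon
Reagents that add atoms: none
Why: Dithionite reduction of a quinone to the hydroquinone, with no effect on alkenes or the carbamate.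

Step 17
Reactants: 29 hydroquinone
Product: 30 bis(triisopropylsilyl) ether of the hydroquinone
Conditions: i-Pr3SiCl, imidazole, DMF, rt, argon
Reagents that add atoms: chlorotriisopropylsilane CC(C)[Si](Cl)(C(C)C)C(C)C
Why: Silylation of both phenols, so that only the enolate oxygen is sulfated in step 18; the hindered aryl silyl ethers withstand MeLi and fall to fluoride.

Step 18
Reactants: 30 bis(triisopropylsilyl) ether of the hydroquinone
Product: 32 sodium (Z)-enol sulfate with both phenols silylated, via lithium enolate 31 (not isolated)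
Conditions: MeLi, THF, −78 → 0 °C; SO3·NMe3, THF/DMF, −40 °C → rt; aq. NaHCO3
Reagents that add atoms: sulfur trioxide–trimethylamine complex C[N+](C)(C)S(=O)(=O)[O-]; sodium hydrogencarbonate [Na+].OC(=O)[O-]
Why: Decarbamoylation of an enol carbamate by MeLi (addition to the carbamate carbonyl; vinylic deprotonation at C20 needs s-BuLi/diamine bases) should release the lithium enolate with the C13=C20 geometry intact, and the sulfur electrophile then sulfates it on oxygen because C-attack is blocked at the fully substituted C13.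

Step 19
Reactants: 32 sodium (Z)-enol sulfate with both phenols silylated
Product: 34 target hydroquinone enol hydrogen sulfate, via sodium salt 33 (not isolated)
Conditions: KHF2, MeOH, rt, argon; then HCl (1.0 equiv, 0.1 M aq.), 0 °C, extraction into n-BuOH
Reagents that add atoms: none
Why: Fluoride cleavage of phenolic silyl ethers under near-neutral conditions that an enol sulfate anion tolerates, followed by a brief cold proton exchange to the drawn acid form.

Compound list
1 | (+)-sclareolide, (3aR,5aS,9aS,9bR)-3a,6,6,9a-tetramethyldecahydronaphtho[2,1-b]furan-2(1H)-one | O=C1C[C@H]2[C@](C)(O1)CC[C@H]3C(C)(C)CCC[C@]23C | starting material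
2 | 11-homodrimane-8α,12-diol (8α-OH, 8β-CH3, 9β-CH2CH2OH; C5, C9, C10 as in 1) | OCC[C@H]1[C@](C)(O)CC[C@H]2C(C)(C)CCC[C@]12C | intermediate
3 | 12-acetoxy-11-homodriman-8α-ol | CC(=O)OCC[C@H]1[C@](C)(O)CC[C@H]2C(C)(C)CCC[C@]12C | intermediate
4 | 11-homodrim-7-en-12-yl acetate (5α-H, 9α-H, 10β-CH3) | CC1=CC[C@H]2C(C)(C)CCC[C@]2(C)[C@H]1CCOC(C)=O | intermediate
5 | 11-homodrim-7-en-12-ol | CC1=CC[C@H]2C(C)(C)CCC[C@]2(C)[C@H]1CCO | intermediate
6 | 12-iodo-11-homodrim-7-ene | CC1=CC[C@H]2C(C)(C)CCC[C@]2(C)[C@H]1CCI | intermediate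
7 | terminal alkyne, 12-ethynyl-11-homodrim-7-ene (C13≡C20H) | CC1=CC[C@H]2C(C)(C)CCC[C@]2(C)[C@H]1CCC#C | intermediate
8 | lithium acetylide of 7 | CC1=CC[C@H]2C(C)(C)CCC[C@]2(C)[C@H]1CCC#C[Li] | intermediate
9 | lithium ynolate (C13≡C20–OLi) | CC1=CC[C@H]2C(C)(C)CCC[C@]2(C)[C@H]1CCC#CO[Li] | intermediate
10 | ynol carbamate, alkynyl N,N-diisopropylcarbamate (C13≡C20–O) | CC1=CC[C@H]2C(C)(C)CCC[C@]2(C)[C@H]1CCC#COC(=O)N(C(C)C)C(C)C | intermediate
11 | pent-4-yn-1-ol | C#CCCCO | starting material
12 | (E)-alkenylalane from carboalumination (O-aluminated) | C[Al](C)/C=C(\C)CCCO[Al](C)C | intermediate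
13 | (E)-3-methylhex-2-ene-1,6-diol | OC/C=C(\C)CCCO | intermediate
14 | (E)-1,6-dibromo-3-methylhex-2-ene | BrC/C=C(\C)CCCBr | intermediate
15 | (E)-(8-bromo-5-methyloct-4-en-1-yn-1-yl)trimethylsilane | C[Si](C)(C)C#CC/C=C(\C)CCCBr | intermediate
16 | Grignard reagent of 15 | C[Si](C)(C)C#CC/C=C(\C)CCC[Mg]Br | intermediate
17 | alkylcopper reagent from 16 | C[Si](C)(C)C#CC/C=C(\C)CCC[Cu] | intermediate
18 | alkenylcopper adduct (Cu on C20, cis to C14; O cis to C12) | CC1=CC[C@H]2C(C)(C)CCC[C@]2(C)[C@H]1CC/C(=C(\OC(=O)N(C(C)C)C(C)C)[Cu])CCC/C(C)=C/CC#C[Si](C)(C)C | intermediate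
19 | (Z)-enol N,N-diisopropylcarbamate with (E)-skipped enyne, alkyne C-silylated | CC1=CC[C@H]2C(C)(C)CCC[C@]2(C)[C@H]1CC/C(=C\OC(=O)N(C(C)C)C(C)C)CCC/C(C)=C/CC#C[Si](C)(C)C | intermediate
20 | (Z)-enol N,N-diisopropylcarbamate with (E)-skipped terminal enyne (key-step precursor) | CC1=CC[C@H]2C(C)(C)CCC[C@]2(C)[C@H]1CC/C(=C\OC(=O)N(C(C)C)C(C)C)CCC/C(C)=C/CC#C | intermediate
21 | (E)-(2-bromovinyl)trimethylsilane | C[Si](C)(C)/C=C/Br | starting material
22 | chromium hexacarbonyl Cr(CO)6 | O=C=[Cr](=C=O)(=C=O)(=C=O)(=C=O)=C=O | starting material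
23 | (E)-2-(trimethylsilyl)vinyllithium | C[Si](C)(C)/C=C/[Li] | intermediate
24 | lithium pentacarbonyl[(E)-3-(trimethylsilyl)acryloyl]chromate | [Li+].C[Si](C)(C)/C=C/C([O-])=[Cr](=C=O)(=C=O)(=C=O)(=C=O)=C=O | intermediate
25 | pentacarbonyl{methoxy[(E)-2-(trimethylsilyl)vinyl]carbene}chromium | C[Si](C)(C)/C=C/C(OC)=[Cr](=C=O)(=C=O)(=C=O)(=C=O)=C=O | intermediate
26 | aryl trimethylsilyl ether of 27 | CC1=CC[C@H]2C(C)(C)CCC[C@]2(C)[C@H]1CC/C(=C\OC(=O)N(C(C)C)C(C)C)CCC/C(C)=C/Cc1cc(OC)ccc1O[Si](C)(C)C | intermediate
27 | 4-methoxyphenol of the full skeleton (OH on Ar-C2, OMe on Ar-C5; key-step product) | CC1=CC[C@H]2C(C)(C)CCC[C@]2(C)[C@H]1CC/C(=C\OC(=O)N(C(C)C)C(C)C)CCC/C(C)=C/Cc1cc(OC)ccc1O | intermediate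
28 | 2-alkyl-1,4-benzoquinone with enol carbamate | CC1=CC[C@H]2C(C)(C)CCC[C@]2(C)[C@H]1CC/C(=C\OC(=O)N(C(C)C)C(C)C)CCC/C(C)=C/CC1=CC(=O)C=CC1=O | intermediate
29 | hydroquinone with enol carbamate | CC1=CC[C@H]2C(C)(C)CCC[C@]2(C)[C@H]1CC/C(=C\OC(=O)N(C(C)C)C(C)C)CCC/C(C)=C/Cc1cc(O)ccc1O | intermediate
30 | bis(triisopropylsilyl) ether of 29 | CC1=CC[C@H]2C(C)(C)CCC[C@]2(C)[C@H]1CC/C(=C\OC(=O)N(C(C)C)C(C)C)CCC/C(C)=C/Cc1cc(O[Si](C(C)C)(C(C)C)C(C)C)ccc1O[Si](C(C)C)(C(C)C)C(C)C | intermediate
31 | lithium (Z)-enolate (O on C20, cis to C12) | CC1=CC[C@H]2C(C)(C)CCC[C@]2(C)[C@H]1CC/C(=C\O[Li])CCC/C(C)=C/Cc1cc(O[Si](C(C)C)(C(C)C)C(C)C)ccc1O[Si](C(C)C)(C(C)C)C(C)C | intermediate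
32 | sodium (Z)-enol sulfate, phenols as triisopropylsilyl ethers | CC1=CC[C@H]2C(C)(C)CCC[C@]2(C)[C@H]1CC/C(=C\OS(=O)(=O)[O-])CCC/C(C)=C/Cc1cc(O[Si](C(C)C)(C(C)C)C(C)C)ccc1O[Si](C(C)C)(C(C)C)C(C)C.[Na+] | intermediate
33 | sodium salt of the target | CC1=CC[C@H]2C(C)(C)CCC[C@]2(C)[C@H]1CC/C(=C\OS(=O)(=O)[O-])CCC/C(C)=C/Cc1cc(O)ccc1O.[Na+] | intermediate
34 | CNP0476859.3, hydroquinone (Z)-enol hydrogen sulfate | CC1=CC[C@H]2C(C)(C)CCC[C@]2(C)[C@H]1CC/C(=C\OS(=O)(=O)O)CCC/C(C)=C/Cc1cc(O)ccc1O | target

Total step count: 19 steps. Longest linear sequence: 15 steps (steps 1–7, 11, 12, 14–19).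

Steps most likely to fail

Step 14 (benzannulation). The carbene complex and the alkyne may oligomerise or decompose thermally before productive insertion. A second alkyne may be taken up, or the silyl shift may stay incomplete, so the limiting enyne would be consumed without clean arene formation. The fallback gives up building the arene and brings it in preformed; it sets out from dibromide 14 and ynol carbamate 10 and comes back at quinone 28. Dibromide 14 is coupled at its allylic bromide with 2,5-dimethoxyphenylmagnesium bromide (CuBr·SMe2 10 mol%, THF, −20 °C) to give (E)-2-(6-bromo-3-methylhex-2-en-1-yl)-1,4-dimethoxybenzene F1. Mg in Et2O turns this into its Grignard reagent F2, and CuBr·SMe2 into the alkylcopper reagent F3. Syn-carbocupration of 10, as in step 11, gives the alkenylcopper adduct F4, and aqueous NH4Cl gives the dimethoxyarene (Z)-enol carbamate F5. Oxidation of F5 with (NH4)2Ce(NO3)6 in MeCN/H2O at 0 °C gives quinone 28, and the route continues with step 16.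

Step 18 (enolate release and sulfation). Attack of the aggregated lithium enolate on the sparingly soluble amine–SO3 complex may be slow. Proton transfer back to the aldehyde, or competing metalation at C20, would then erode yield and enol geometry. The fallback introduces the sulfate as a protected diester; it sets out from 30 and comes back at 32. Enolate 31 is generated as before and trapped at −78 °C with 2,2,2-trichloroethyl chlorosulfate, a far stronger sulfur electrophile, to give the enol 2,2,2-trichloroethyl sulfate diester F6. Zn dust with HCO2NH4 in MeOH at rt then removes the trichloroethyl group reductively, and NaHCO3 work-up gives 32.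

Step 3 (dehydration). Proton loss from the C8 cation may be unselective (towards C17 or C9), and prolonged acid contact may move the double bond on to the tetrasubstituted Δ8(9) position. The result would be an alkene mixture that is hard to separate. The fallback separates elimination from double-bond placement; it sets out from 3 and comes back at 4. SOCl2 in pyridine/CH2Cl2 at −78 °C eliminates through the chlorosulfite, and because the 8α-oxygen is equatorial only a methyl hydrogen is antiperiplanar, so the exocyclic alkene 11-homodrim-8(17)-en-12-yl acetate F7 should form. RhCl3·3H2O (cat.) in EtOH at 75 °C then moves the double bond into the ring by a metal hydride shift that takes the accessible C7 hydrogen and not the hindered C9 methine, giving 4.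

Further compounds
F1 | step 14 | (E)-2-(6-bromo-3-methylhex-2-en-1-yl)-1,4-dimethoxybenzene | COc1ccc(OC)c(C/C=C(\C)CCCBr)c1
F2 | step 14 | Grignard reagent of F1 | COc1ccc(OC)c(C/C=C(\C)CCC[Mg]Br)c1
F3 | step 14 | alkylcopper reagent from F2 | COc1ccc(OC)c(C/C=C(\C)CCC[Cu])c1
F4 | step 14 | alkenylcopper adduct of F3 and 10 (Cu on C20) | CC1=CC[C@H]2C(C)(C)CCC[C@]2(C)[C@H]1CC/C(=C(\OC(=O)N(C(C)C)C(C)C)[Cu])CCC/C(C)=C/Cc1cc(OC)ccc1OC
F5 | step 14 | dimethoxyarene (Z)-enol carbamate | CC1=CC[C@H]2C(C)(C)CCC[C@]2(C)[C@H]1CC/C(=C\OC(=O)N(C(C)C)C(C)C)CCC/C(C)=C/Cc1cc(OC)ccc1OC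
F6 | step 18 | (Z)-enol 2,2,2-trichloroethyl sulfate diester, phenols as triisopropylsilyl ethers | CC1=CC[C@H]2C(C)(C)CCC[C@]2(C)[C@H]1CC/C(=C\OS(=O)(=O)OCC(Cl)(Cl)Cl)CCC/C(C)=C/Cc1cc(O[Si](C(C)C)(C(C)C)C(C)C)ccc1O[Si](C(C)C)(C(C)C)C(C)C
F7 | step 3 | 11-homodrim-8(17)-en-12-yl acetate | C=C1CC[C@H]2C(C)(C)CCC[C@]2(C)[C@H]1CCOC(C)=O
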